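You read at 3.0 d, and your hunch is that slow dosing buys target. Here is the problem, then my number.

| flask | substrate | coupling partner | remark | time |
|---|---|---|---|---|
| alder | 23 mM | 1.3 equiv | run made earlier |  |
| birch | 15 mM | 1.3 equiv | run made earlier |  |
| maple | 34 mM | 1.3 equiv | run made earlier |  |
| noon | 23 mM | 1.30 equiv | a single well-mixed tank run continuously and read at steady state, 3.0 d in it on average |  |
| spring | 23 mM (fed, over 2.40 d) | 1.30 equiv | a stirred flask in which substrate is dosed at a steady rate over 2.40 d without added volume, worked up at 3.0 d | 3.0 d |
| dusk | 23 mM | 1.30 equiv (fed, over 2.40 d) | a stirred flask in which coupling partner is dosed at a steady rate over 2.40 d without added volume, worked up at 3.0 d | 3.0 d |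
| autumn | 23 mM | 1.30 equiv | a closed flask charged with all of it at once and left for 3.0 d | 3.0 d |

| run | time / d | target / % | substrate / % |
|---|---|---|---|
| alder | 0.250 | 9.1 | 90.8 |
| alder | 0.333 | 31.9 | 59.7 |
| alder | 0.500 | 56.6 | 16.8 |
| alder | 0.833 | 56.8 | 1.2 |
| alder | 1.25 | 55.9 | 0.6 |
| alder | 2.08 | 55.4 | 0.3 |
| alder | 3.00 | 56.7 | 0.7 |
| birch | 0.125 | 1.2 | 101.0 |
| birch | 0.333 | 1.6 | 99.9 |
| birch | 0.625 | 14.1 | 79.7 |
| birch | 1.04 | 48.6 | 22.3 |
| birch | 1.67 | 54.5 | 4.5 |
| birch | 2.08 | 55.1 | 2.2 |
| birch | 2.50 | 54.7 | 0 |
| maple | 0.125 | 12.9 | 85.7 |
| maple | 0.333 | 64.5 | 4.8 |
| maple | 0.625 | 58.4 | 0.9 |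
| maple | 1.04 | 56.3 | 0 |
| maple | 1.67 | 56.8 | 0 |
| maple | 2.08 | 55.9 | 0.9 |
| maple | 2.50 | 57.0 | 1.0 |

(each reading ± 1 percentage point)

- the stated concentrations are those of everything mixed, before any reaction; amounts are the same in each set-up
- steps that have been proposed: substrate + coupling partner + by-product -> target + 2 by-product; substrate + coupling partner -> target + by-product; target <-> isomer of the product; substrate -> decomposition product
- the feed brings no volume worth counting
- the earlier runs were made in a closed, stirred flask

- the set-up with the highest amount of target at the outlet or at the end, in percent of the substrate put in ("none" if the first two lie within 2 percentage points) (noon / spring / dusk / autumn / none)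
- amount of target at the outlet or at the end, in percent of the substrate put in, noon
- amount of target at the outlet or at the end, in percent of the substrate put in, spring
- amount of target at the outlet or at the end, in percent of the substrate put in, dusk
- amount of target at the outlet or at the end, in percent of the substrate put in, autumn

Freeze one thing: the plateau share 56.0%, the fraction of the charge standing as target once the substrate has reacted and the readings stop moving. I average it from the late alder readings.

Maple reads 64.5% at 0.333 d, which is kinetic control, then 58.4% at 0.625 d, on its way to the plateau of thermodynamic control. Those two readings stand 0.292 d apart. Late maple averages 56.6% and late birch 54.8%, and these averages lie 1.8 percentage points apart.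

My rule, at 1.30 equiv of coupling partner and once the readings have levelled, is that target at the end equals the plateau share times the fraction of the charge converted. Autumn should therefore give 56.0%. In spring and dusk the dose stops at 2.40 d, and the tail of 0.600 d is longer than that gap in maple, so I put both near 56.0% as well. Noon should sit somewhat lower, on my guess that its outlet still carries substrate. I say none.

The forecast also says none: noon 55% (51.5% to 57%), spring 56.3% (54.8% to 57.5%), dusk 55.2% (53% to 56.8%), autumn 56.3% (55.2% to 57.5%). Its noon uses “conversion about 95%”. Its autumn stands 0.3 points above my share.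

The flask gives none: noon 54.5%, spring 55.7%, dusk 55.1%, autumn 55.7%.

    substrate + coupling partner + by-product → target + 2 by-product (k = 1500 L² mol⁻² h⁻¹)
    substrate + coupling partner → target + by-product (k = 0.00950 L mol⁻¹ h⁻¹)
    target ⇌ isomer of the product (K = 0.790, k = 0.170 h⁻¹)
    substrate → decomposition product (k = 4.00 × 10⁻⁴ h⁻¹)

The gradual adding of substrate makes no difference in spring. The plateau share, applied to autumn's whole charge, reads 0.30 points above the flask, against a scatter of 1 point. Applied to spring with the dose put in over a tenth of the run, it again reads 56.0%, and that flask gives 55.7%.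

The numbers in the tables are simulated with constants of no real substance; noise was put on by code.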